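The ten-membered lactone ring is closed last across C4–C5. The step exploits that C4 is a ring methylene bonded directly to C5 of the E-configured C5=C6 alkene. The precursor is an open-chain C9 ester: its acyl part ends in a C3=C4 vinyl group next to the silylated (R)-C2 carbinol, its alcohol part carries the E-iodoalkene at C5 and a trans-7,8-acetonide derived from D-tartrate. In one operation, hydroboration places boron on C4 and palladium joins C4 to C5, giving the macrocycle with alkene geometry and all four stereocentres already in place. Acylation of C2 with a muconate half-ester and one acidic deprotection finish the synthesis.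

Key step: step 11

Remark: atoms are numbered as in the lactone (C1 carbonyl carbon to C9, the propyl-bearing carbon); the carbon that becomes C8 keeps one geometry throughout, and its descriptor changes (S in the esters, amide and ketone, R in the acetonide alcohols and their esters, S in the target) only because CIP priorities change.

Step 1
Reactants: 1 dimethyl (4S,5S)-2,2-dimethyl-1,3-dioxolane-4,5-dicarboxylate (dimethyl 2,3-O-isopropylidene-D-tartrate)
Product: 2 methyl (4S,5R)-5-(hydroxymethyl)-2,2-dimethyl-1,3-dioxolane-4-carboxylate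
Conditions: NaBH4 (0.6 equiv), MeOH, −10 → 0 °C
Reagents that add atoms: none
Why: Partial NaBH4 reduction of an α-alkoxy-activated methyl ester (chemoselective ester-to-alcohol reduction): because 1 is C2-symmetric either ester gives the same mono-alcohol, the stereocentres are not touched, and water-soluble diol and unreacted diester are separated easily.

Step 2
Reactants: 2 methyl (4S,5R)-5-(hydroxymethyl)-2,2-dimethyl-1,3-dioxolane-4-carboxylate
Product: 3 methyl (4S,5S)-5-formyl-2,2-dimethyl-1,3-dioxolane-4-carboxylate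
Conditions: Dess–Martin periodinane, pyridine, CH2Cl2, 0 °C → rt; used crude
Reagents that add atoms: none
Why: Dess–Martin oxidation of the primary alcohol under buffered, non-basic conditions should give the α-alkoxy aldehyde without epimerisation, the trans-dioxolane being the stable arrangement in any case.

Step 3
Reactants: 3 methyl (4S,5S)-5-formyl-2,2-dimethyl-1,3-dioxolane-4-carboxylate
Product: 4 methyl (4S,5R)-5-[(E)-2-iodoethenyl]-2,2-dimethyl-1,3-dioxolane-4-carboxylate
Conditions: CrCl2 (6 equiv), CHI3 (2 equiv), THF/dioxane, 0 °C → rt, dark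
Reagents that add atoms: iodoform, IC(I)I
Why: Takai iodo-olefination: the geminal dichromium species ICH(CrCl2)2 formed from CHI3 and divalent chromium adds to the aldehyde and eliminates anti to give the E-iodoalkene, and it leaves the methyl ester alone.

Step 4
Reactants: 4 methyl (4S,5R)-5-[(E)-2-iodoethenyl]-2,2-dimethyl-1,3-dioxolane-4-carboxylate
Product: 5 (4S,5R)-5-[(E)-2-iodoethenyl]-N-methoxy-N,2,2-trimethyl-1,3-dioxolane-4-carboxamide
Conditions: MeNHOMe·HCl, AlMe3, CH2Cl2, 0 °C → rt
Reagents that add atoms: N,O-dimethylhydroxylamine hydrochloride, CNOC.Cl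
Why: Weinreb amide formation by aminolysis of the methyl ester with MeAl(Cl)N(Me)OMe made from AlMe3, conditions under which alkenyl iodides and acetonides are inert.

Step 5
Reactants: 5 (4S,5R)-5-[(E)-2-iodoethenyl]-N-methoxy-N,2,2-trimethyl-1,3-dioxolane-4-carboxamide; 6 propylmagnesium bromide
Product: 7 1-[(4S,5R)-5-[(E)-2-iodoethenyl]-2,2-dimethyl-1,3-dioxolan-4-yl]butan-1-one
Conditions: THF, −78 → 0 °C; then pH 7 buffer
Reagents that add atoms: none
Why: Grignard addition to a Weinreb amide: the magnesium-chelated tetrahedral adduct survives until work-up so that only the ketone forms, and at low temperature PrMgBr does not exchange with the alkenyl iodide.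

Step 6
Reactants: 7 1-[(4S,5R)-5-[(E)-2-iodoethenyl]-2,2-dimethyl-1,3-dioxolan-4-yl]butan-1-one
Product: 8 (1S)-1-[(4R,5R)-5-[(E)-2-iodoethenyl]-2,2-dimethyl-1,3-dioxolan-4-yl]butan-1-ol
Conditions: KBH(s-Bu)3, THF, −78 °C; then H2O
Reagents that add atoms: none
Why: Felkin–Anh (non-chelation) ketone reduction: the bulky hydride with a poorly coordinating potassium counter-ion attacks anti to the C8–O bond of the dioxolane, which should set C9 as S, syn to the C8 oxygen.

Step 7
Reactants: 9 (2R)-but-3-ene-1,2-diol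
Product: 10 (3R)-3,4-bis[(tert-butyldimethylsilyl)oxy]but-1-ene
Conditions: TBSCl (2.4 equiv), imidazole, DMF, rt
Reagents that add atoms: tert-butyldimethylsilyl chloride, CC(C)(C)[Si](C)(C)Cl
Why: Imidazole-promoted silyl ether formation on both hydroxyl groups, in which no bond to the stereocentre is broken.

Step 8
Reactants: 10 (3R)-3,4-bis[(tert-butyldimethylsilyl)oxy]but-1-ene
Product: 11 (2R)-2-[(tert-butyldimethylsilyl)oxy]but-3-en-1-ol
Conditions: HF·pyridine, pyridine, THF, 0 °C
Reagents that add atoms: none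
Why: Selective desilylation: buffered HF·pyridine cleaves the unhindered primary silyl ether much faster than the secondary allylic one, and the acidic medium gives no silyl migration.

Step 9
Reactants: 11 (2R)-2-[(tert-butyldimethylsilyl)oxy]but-3-en-1-ol
Product: 13 (2R)-2-[(tert-butyldimethylsilyl)oxy]but-3-enoic acid, via silyloxy aldehyde 12 (not isolated)
Conditions: TEMPO (0.2 equiv), PhI(OAc)2 (2.2 equiv), MeCN/pH 7 buffer, 0 °C → rt
Reagents that add atoms: water, O
Why: TEMPO/PhI(OAc)2 oxoammonium oxidation carries the primary alcohol through aldehyde 12 and its hydrate to the acid under near-neutral conditions that leave the vinyl group, the silyl ether and the C2 configuration alone.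

Step 10
Reactants: 8 (1S)-1-[(4R,5R)-5-[(E)-2-iodoethenyl]-2,2-dimethyl-1,3-dioxolan-4-yl]butan-1-ol; 13 (2R)-2-[(tert-butyldimethylsilyl)oxy]but-3-enoic acid
Product: 14 (1S)-1-[(4R,5R)-5-[(E)-2-iodoethenyl]-2,2-dimethyl-1,3-dioxolan-4-yl]butyl (2R)-2-[(tert-butyldimethylsilyl)oxy]but-3-enoate
Conditions: DCC (1.3 equiv), DMAP (0.2 equiv), CH2Cl2, 0 °C → rt
Reagents that add atoms: none
Why: Steglich esterification: the C9 oxygen attacks the activated acid so that C9 keeps its configuration, and substoichiometric DMAP in the cold limits enolisation at C2.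

Step 11
Reactants: 14 (1S)-1-[(4R,5R)-5-[(E)-2-iodoethenyl]-2,2-dimethyl-1,3-dioxolan-4-yl]butyl (2R)-2-[(tert-butyldimethylsilyl)oxy]but-3-enoate
Product: 16 (2R,5E,7R,8R,9S)-2-[(tert-butyldimethylsilyl)oxy]-7,8-(isopropylidenedioxy)-9-propylnon-5-en-9-olide, via C4 alkylborane 15 (not isolated)
Conditions: 9-BBN (1.5 equiv), THF, 0 °C → rt; then syringe-pump addition to PdCl2(dppf) (20 mol %), AsPh3 (20 mol %), Cs2CO3 (3 equiv), H2O (40 equiv), DMF/THF, 50 °C, final 1 mM
Reagents that add atoms: none
Why: Proposed new method: 9-BBN adds anti-Markovnikov to the monosubstituted C3=C4 alkene to put boron on C4 (15); base then forms the borate, zerovalent palladium inserts into the C5–I bond with retention of the E geometry, the C4 alkyl group passes from boron to palladium within the same molecule, and C(sp3)–C(sp2) reductive elimination forms C4–C5. The closest known reaction type is the intramolecular B-alkyl Suzuki–Miyaura macrocyclisation, established for rings of twelve or more members, so the ten-membered case is an extension that has not been shown. The ten-membered lactone ring closes by reductive elimination from an eleven-membered palladacycle (Pd, C5 to C9, the ring oxygen, C1 to C4), with the trans-acetonide and the E-alkene holding the C5–C9 half in a turn. No stereocentre is formed: C3 and C4 become methylene groups and C2, C7, C8 and C9 are spectators. The step needs chemoselective hydroboration, secured by the much faster reaction of 9-BBN with a terminal vinyl group than with a 1,2-disubstituted iodoalkene or an ester, and it needs C2 to stay intact, secured because C2 is no longer allylic once boron is on C4 and Cs2CO3 is too weak a base to enolise the α-silyloxy ester. Oligomerisation is held back by slow addition of the borane to a dilute solution of the catalyst.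

Step 12
Reactants: 16 (2R,5E,7R,8R,9S)-2-[(tert-butyldimethylsilyl)oxy]-7,8-(isopropylidenedioxy)-9-propylnon-5-en-9-olide
Product: 17 (2R,5E,7R,8R,9S)-2-hydroxy-7,8-(isopropylidenedioxy)-9-propylnon-5-en-9-olide
Conditions: HF·pyridine, pyridine, THF, 0 °C → rt
Reagents that add atoms: none
Why: Fluoride-mediated desilylation with buffered HF·pyridine, which is non-basic (no C2 epimerisation or lactone opening) and leaves the acetonide intact.

Step 13
Reactants: 18 (2E,4E)-hexa-2,4-dienedioic acid ((2E,4E)-muconic acid)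
Product: 19 (2E,4E)-6-(tert-butoxy)-6-oxohexa-2,4-dienoic acid
Conditions: Me2NCH(Ot-Bu)2 (0.9 equiv), DMF/toluene, 80 °C
Reagents that add atoms: N,N-dimethylformamide di-tert-butyl acetal, CN(C)C(OC(C)(C)C)OC(C)(C)C
Why: tert-Butyl ester formation with the formamide acetal as limiting reagent (statistical mono-esterification of a symmetric diacid), after which the neutral diester is removed by bicarbonate extraction and the sparingly soluble diacid by filtration, the E,E geometry being unaffected.

Step 14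
Reactants: 17 (2R,5E,7R,8R,9S)-2-hydroxy-7,8-(isopropylidenedioxy)-9-propylnon-5-en-9-olide; 19 (2E,4E)-6-(tert-butoxy)-6-oxohexa-2,4-dienoic acid
Product: 20 tert-butyl (2R,5E,7R,8R,9S)-7,8-(isopropylidenedioxy)-9-propylnon-5-en-9-olid-2-yl (2E,4E)-hexa-2,4-dienedioate
Conditions: EDC·HCl, DMAP (0.2 equiv), CH2Cl2, 0 °C → rt
Reagents that add atoms: none
Why: Steglich-type carbodiimide esterification of the C2 hydroxyl, with retention at C2 because the C2–O bond is not broken.

Step 15
Reactants: 20 tert-butyl (2R,5E,7R,8R,9S)-7,8-(isopropylidenedioxy)-9-propylnon-5-en-9-olid-2-yl (2E,4E)-hexa-2,4-dienedioate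
Product: 21 (2E,4E)-6-{[(2R,5E,7R,8S,9S)-7,8-dihydroxy-9-propylnon-5-en-9-olid-2-yl]oxy}-6-oxohexa-2,4-dienoic acid (CNP0476488.1)
Conditions: TFA/CH2Cl2/H2O (10:10:1), 0 °C → rt
Reagents that add atoms: none
Why: Acidolysis: trifluoroacetic acid cleaves the tert-butyl ester by the tert-butyl cation pathway and hydrolyses the trans-fused acetonide in the same flask, while the lactone, the C2 ester and the three E alkenes are stable to non-nucleophilic acid.

Compound list
1 | dimethyl (4S,5S)-2,2-dimethyl-1,3-dioxolane-4,5-dicarboxylate | COC(=O)[C@H]1OC(C)(C)O[C@@H]1C(=O)OC | starting material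
2 | methyl (4S,5R)-5-(hydroxymethyl)-2,2-dimethyl-1,3-dioxolane-4-carboxylate | COC(=O)[C@H]1OC(C)(C)O[C@@H]1CO | intermediate
3 | methyl (4S,5S)-5-formyl-2,2-dimethyl-1,3-dioxolane-4-carboxylate | COC(=O)[C@H]1OC(C)(C)O[C@@H]1C=O | intermediate
4 | methyl (4S,5R)-5-[(E)-2-iodoethenyl]-2,2-dimethyl-1,3-dioxolane-4-carboxylate | COC(=O)[C@H]1OC(C)(C)O[C@@H]1/C=C/I | intermediate
5 | (4S,5R)-5-[(E)-2-iodoethenyl]-N-methoxy-N,2,2-trimethyl-1,3-dioxolane-4-carboxamide | CON(C)C(=O)[C@H]1OC(C)(C)O[C@@H]1/C=C/I | intermediate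
6 | propylmagnesium bromide | CCC[Mg]Br | starting material
7 | 1-[(4S,5R)-5-[(E)-2-iodoethenyl]-2,2-dimethyl-1,3-dioxolan-4-yl]butan-1-one | CCCC(=O)[C@H]1OC(C)(C)O[C@@H]1/C=C/I | intermediate
8 | (1S)-1-[(4R,5R)-5-[(E)-2-iodoethenyl]-2,2-dimethyl-1,3-dioxolan-4-yl]butan-1-ol | CCC[C@H](O)[C@H]1OC(C)(C)O[C@@H]1/C=C/I | intermediate
9 | (2R)-but-3-ene-1,2-diol | OC[C@H](O)C=C | starting material
10 | (3R)-3,4-bis[(tert-butyldimethylsilyl)oxy]but-1-ene | CC(C)(C)[Si](C)(C)OC[C@H](O[Si](C)(C)C(C)(C)C)C=C | intermediate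
11 | (2R)-2-[(tert-butyldimethylsilyl)oxy]but-3-en-1-ol | OC[C@H](O[Si](C)(C)C(C)(C)C)C=C | intermediate
12 | (2R)-2-[(tert-butyldimethylsilyl)oxy]but-3-enal | O=C[C@H](O[Si](C)(C)C(C)(C)C)C=C | intermediate (not isolated)
13 | (2R)-2-[(tert-butyldimethylsilyl)oxy]but-3-enoic acid | OC(=O)[C@H](O[Si](C)(C)C(C)(C)C)C=C | intermediate
14 | (1S)-1-[(4R,5R)-5-[(E)-2-iodoethenyl]-2,2-dimethyl-1,3-dioxolan-4-yl]butyl (2R)-2-[(tert-butyldimethylsilyl)oxy]but-3-enoate (key-step precursor) | CCC[C@H](OC(=O)[C@H](O[Si](C)(C)C(C)(C)C)C=C)[C@H]1OC(C)(C)O[C@@H]1/C=C/I | intermediate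
15 | (1S)-1-[(4R,5R)-5-[(E)-2-iodoethenyl]-2,2-dimethyl-1,3-dioxolan-4-yl]butyl (2R)-4-(9-borabicyclo[3.3.1]nonan-9-yl)-2-[(tert-butyldimethylsilyl)oxy]butanoate | CCC[C@H](OC(=O)[C@H](O[Si](C)(C)C(C)(C)C)CCB2C3CCCC2CCC3)[C@H]1OC(C)(C)O[C@@H]1/C=C/I | intermediate (not isolated)
16 | (2R,5E,7R,8R,9S)-2-[(tert-butyldimethylsilyl)oxy]-7,8-(isopropylidenedioxy)-9-propylnon-5-en-9-olide (key-step product) | CCC[C@@H]1OC(=O)[C@H](O[Si](C)(C)C(C)(C)C)CC/C=C/[C@H]2OC(C)(C)O[C@H]12 | intermediate
17 | (2R,5E,7R,8R,9S)-2-hydroxy-7,8-(isopropylidenedioxy)-9-propylnon-5-en-9-olide | CCC[C@@H]1OC(=O)[C@H](O)CC/C=C/[C@H]2OC(C)(C)O[C@H]12 | intermediate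
18 | (2E,4E)-hexa-2,4-dienedioic acid | OC(=O)/C=C/C=C/C(=O)O | starting material
19 | (2E,4E)-6-(tert-butoxy)-6-oxohexa-2,4-dienoic acid | OC(=O)/C=C/C=C/C(=O)OC(C)(C)C | intermediate
20 | tert-butyl (2R,5E,7R,8R,9S)-7,8-(isopropylidenedioxy)-9-propylnon-5-en-9-olid-2-yl (2E,4E)-hexa-2,4-dienedioate | CCC[C@@H]1OC(=O)[C@H](OC(=O)/C=C/C=C/C(=O)OC(C)(C)C)CC/C=C/[C@H]2OC(C)(C)O[C@H]12 | intermediate
21 | (2E,4E)-6-{[(2R,5E,7R,8S,9S)-7,8-dihydroxy-9-propylnon-5-en-9-olid-2-yl]oxy}-6-oxohexa-2,4-dienoic acid | CCC[C@@H]1OC(=O)[C@H](OC(=O)/C=C/C=C/C(=O)O)CC/C=C/[C@@H](O)[C@@H]1O | target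

Total step count: 15. Longest linear sequence: 11 steps (steps 1–6, 10, 11, 12, 14 and 15).

Steps most likely to fail

Step 11 (the step that bears the label). The strained transannular transmetalation may be slow, so that intermolecular coupling to oligomers, protodeboronation or β-hydride elimination take over. The fallback uses known chemistry only: it forms the same C4–C5 bond between two molecules and closes the ring at the lactone instead. It sets out from bis-silyl ether 10 and iodoalkenyl alcohol 8. 9-BBN adds to 10 to give the bis-silyloxybutyl borane F1, which is coupled in the same flask with 8 (PdCl2(dppf), AsPh3, Cs2CO3, DMF/THF/H2O, rt) to give the open-chain E-alkene bis-silyl ether F2. Buffered HF·pyridine frees the primary hydroxyl to give the diol F3. TEMPO/PhI(OAc)2 in aqueous MeCN oxidises the primary alcohol selectively, through the hydroxy aldehyde F4, to the seco acid F5. Shiina macrolactonisation (2-methyl-6-nitrobenzoic anhydride, DMAP, CH2Cl2, high dilution) then joins C1 to the C9 oxygen and returns to the route at 16.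

Step 6. Hydride delivery may not be face-selective if the dioxolane oxygen chelates or the Felkin–Anh bias is weak, giving a mixture at C9. The fallback uses the opposite, chelation-controlled mode on purpose and then inverts the centre. It sets out from ketone 7: Zn(BH4)2 in Et2O at −30 °C should give the (1R)-alcohol F6 through the five-membered zinc chelate. Mitsunobu reaction with 4-nitrobenzoic acid (PPh3, DIAD, toluene) inverts C9 to give the (1S)-4-nitrobenzoate F7, and K2CO3 in MeOH removes the ester to return at 8.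

Step 10. During carboxyl activation the C2 hydrogen is both α to the acyl group and allylic, so enolisation may epimerise C2 or move the C3=C4 double bond into conjugation. The fallback keeps the vinyl group masked until the ester bond exists. (R)-α-Hydroxy-γ-butyrolactone is silylated (TBSCl, imidazole) to the silyloxy lactone F8. PhSeNa (from PhSeSePh and NaBH4, DMF, 100 °C) opens it at the O–CH2 carbon to give the saturated selenide acid F9. Steglich esterification of F9 with alcohol 8 (the point where the fallback joins the route material) gives the selenide ester F10. H2O2/pyridine in CH2Cl2 forms the selenoxide F11, whose syn elimination on warming unveils the vinyl group and returns at 14.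

Further compounds
F1 | step 11 | 9-[(3R)-3,4-bis[(tert-butyldimethylsilyl)oxy]butyl]-9-borabicyclo[3.3.1]nonane | CC(C)(C)[Si](C)(C)OC[C@H](O[Si](C)(C)C(C)(C)C)CCB1C2CCCC1CCC2
F2 | step 11 | (1S)-1-[(4R,5R)-5-[(1E,5R)-5,6-bis[(tert-butyldimethylsilyl)oxy]hex-1-en-1-yl]-2,2-dimethyl-1,3-dioxolan-4-yl]butan-1-ol | CCC[C@H](O)[C@H]1OC(C)(C)O[C@@H]1/C=C/CC[C@H](CO[Si](C)(C)C(C)(C)C)O[Si](C)(C)C(C)(C)C
F3 | step 11 | (2R,5E)-2-[(tert-butyldimethylsilyl)oxy]-6-[(4R,5R)-5-[(1S)-1-hydroxybutyl]-2,2-dimethyl-1,3-dioxolan-4-yl]hex-5-en-1-ol | CCC[C@H](O)[C@H]1OC(C)(C)O[C@@H]1/C=C/CC[C@H](CO)O[Si](C)(C)C(C)(C)C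
F4 | step 11 | (2R,5E)-2-[(tert-butyldimethylsilyl)oxy]-6-[(4R,5R)-5-[(1S)-1-hydroxybutyl]-2,2-dimethyl-1,3-dioxolan-4-yl]hex-5-enal | CCC[C@H](O)[C@H]1OC(C)(C)O[C@@H]1/C=C/CC[C@H](C=O)O[Si](C)(C)C(C)(C)C
F5 | step 11 | (2R,5E)-2-[(tert-butyldimethylsilyl)oxy]-6-[(4R,5R)-5-[(1S)-1-hydroxybutyl]-2,2-dimethyl-1,3-dioxolan-4-yl]hex-5-enoic acid | CCC[C@H](O)[C@H]1OC(C)(C)O[C@@H]1/C=C/CC[C@H](C(=O)O)O[Si](C)(C)C(C)(C)C
F6 | step 6 | (1R)-1-[(4R,5R)-5-[(E)-2-iodoethenyl]-2,2-dimethyl-1,3-dioxolan-4-yl]butan-1-ol | CCC[C@@H](O)[C@H]1OC(C)(C)O[C@@H]1/C=C/I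
F7 | step 6 | (1S)-1-[(4R,5R)-5-[(E)-2-iodoethenyl]-2,2-dimethyl-1,3-dioxolan-4-yl]butyl 4-nitrobenzoate | CCC[C@H](OC(=O)c2ccc(cc2)[N+](=O)[O-])[C@H]1OC(C)(C)O[C@@H]1/C=C/I
F8 | step 10 | (3R)-3-[(tert-butyldimethylsilyl)oxy]oxolan-2-one | O=C1OCC[C@H]1O[Si](C)(C)C(C)(C)C
F9 | step 10 | (2R)-2-[(tert-butyldimethylsilyl)oxy]-4-(phenylselanyl)butanoic acid | OC(=O)[C@H](O[Si](C)(C)C(C)(C)C)CC[Se]c1ccccc1
F10 | step 10 | (1S)-1-[(4R,5R)-5-[(E)-2-iodoethenyl]-2,2-dimethyl-1,3-dioxolan-4-yl]butyl (2R)-2-[(tert-butyldimethylsilyl)oxy]-4-(phenylselanyl)butanoate | CCC[C@H](OC(=O)[C@H](O[Si](C)(C)C(C)(C)C)CC[Se]c2ccccc2)[C@H]1OC(C)(C)O[C@@H]1/C=C/I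
F11 | step 10 | (1S)-1-[(4R,5R)-5-[(E)-2-iodoethenyl]-2,2-dimethyl-1,3-dioxolan-4-yl]butyl (2R)-4-(benzeneseleninyl)-2-[(tert-butyldimethylsilyl)oxy]butanoate | CCC[C@H](OC(=O)[C@H](O[Si](C)(C)C(C)(C)C)CC[Se](=O)c2ccccc2)[C@H]1OC(C)(C)O[C@@H]1/C=C/I
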